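**Strategy.** The plan is to form the resorcinol ring A (C4a, C5, C6, C7, C8, C8a) and the pyran ring C (O1, C2, C3, C4, C4a, C8a) of the upper flavan in one late operation. The feature exploited is that the C7 hydroxyl and O1 sit meta on ring A while O1 is joined to C4a through C2–C3–C4: a diazo vinyl ketone on C4 is photolysed to a vinylketene that is trapped by an ethynyl ether on the C2 oxygen and aromatises. The precursor is therefore an open C2–C3–C4 chain with both stereocentres in place, carrying ring B, the benzylated epiafzelechin unit at C4, the O-ethynyl group and the diazo enone.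

Key step: step 18

**Remarks before the steps**

- Abbreviations in names: ArB = 4-(benzyloxy)phenyl; ArD = (2R,3R)-3,5,7-tris(benzyloxy)-2-[4-(benzyloxy)phenyl]chroman-8-yl. Atom labels O1, C2, C3, C4, C4a, C5–C8a are those of the upper flavan and are also used for the corresponding open-chain atoms.
- Assumption: (DHQD)2AQN is taken to open anhydride 12 at the carbonyl that gives (3S)-13, as with simple 3-arylglutaric anhydrides; if the opposite sense is found, the pseudoenantiomeric (DHQ)2AQN is used with no other change.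
- Stereochemical note: the upper unit is 2S,4S (2,4-cis) and the lower unit 2R,3R in benzannulation product 37 and in the target alike. The CIP label at C4 changes along the route only because substituent priorities change.
- Design notes on the precursor:
  - The C4a acyl arm is reduced and carried as a silyl ether while the ethynyl ether is made, because an ester there would lactonise onto the C2 alkoxide and be attacked by n-BuLi. The enone is built afterwards under buffered conditions.
  - The diazo enone 32 is made last, kept cold and dark, and irradiated the same day, since a diazo ketone tethered to an electron-rich alkyne may undergo dark dipolar cycloaddition.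
  - Benzyl ethers protect the lower unit and ring B: all five fall in one hydrogenolysis and the new C7 phenol needs no protection.

**Route**

Step 1
Reactants: 1 (−)-epiafzelechin
Product: 3 (2R,3R)-3,5,7-tris(benzyloxy)-2-[4-(benzyloxy)phenyl]chromane, via 5,7,4'-tribenzyl ether 2 (not isolated)
Conditions: BnBr (5 equiv), K2CO3, DMF, rt; then NaH, 0 °C → rt
Reagents that add atoms: benzyl bromide, BrCc1ccccc1
Why: Williamson etherification: K2CO3 is basic enough to alkylate the three phenols without opening the pyran ring, and NaH then deprotonates the C3 alcohol for the fourth benzylation in the same flask, no stereocentre being involved.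

Step 2
Reactants: 3 tetra-O-benzyl-epiafzelechin
Product: 4 (2R,3R)-8-bromo-3,5,7-tris(benzyloxy)-2-[4-(benzyloxy)phenyl]chromane (ArD–Br)
Conditions: NBS (1.0 equiv), CH2Cl2, −78 °C → 0 °C
Reagents that add atoms: N-bromosuccinimide, O=C1CCC(=O)N1Br
Why: Electrophilic aromatic bromination of the phloroglucinol-type ring, which in benzylated flavan-3-ols goes to C8 (activated by O1 and the C7 ether and less crowded than C6).

Step 3
Reactants: 4 ArD–Br
Product: 6 ArD–CHO (the 8-carbaldehyde), via aryllithium 5 (not isolated)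
Conditions: n-BuLi (1.1 equiv), THF, −78 °C; then DMF; H2O
Reagents that add atoms: N,N-dimethylformamide, CN(C)C=O
Why: Bromine–lithium exchange at −78 °C outruns benzylic or ortho metalation, and formylation of the aryllithium with DMF places the aldehyde carbon (the future C4) on C8 of the lower unit.

Step 4
Reactants: 6 ArD–CHO; 7 dimethyl malonate
Product: 8 dimethyl 2-(ArD-methylidene)malonate
Conditions: 7 (1.2 equiv), piperidine (0.2 equiv), AcOH (0.2 equiv), PhMe, reflux, Dean–Stark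
Reagents that add atoms: none
Why: Knoevenagel condensation of the aryl aldehyde with the malonate under amine–acid catalysis, driven to the arylidene malonate by azeotropic removal of water and leaving the benzyl ethers and the chroman stereocentres untouched.

Step 5
Reactants: 8 arylidene malonate; 7 dimethyl malonate
Product: 9 tetramethyl 2-ArD-propane-1,1,3,3-tetracarboxylate
Conditions: 7 (3 equiv), NaOMe (0.3 equiv), MeOH–THF, 50 °C; AcOH quench
Reagents that add atoms: none
Why: Michael addition of the malonate anion to the doubly activated arylidene malonate, held on the adduct side by excess malonate and catalytic base; the carbon that becomes C4 then carries two identical arms and is not yet stereogenic.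

Step 6
Reactants: 9 tetraester
Product: 11 3-ArD-pentanedioic acid, via tetraacid 10 (not isolated)
Conditions: KOH, EtOH–H2O, 70 °C; HCl to pH 2; then pyridine, 110 °C
Reagents that add atoms: potassium hydroxide, [K+].[OH-]
Why: Ester saponification and thermal decarboxylation of the two malonic acid units (malonic ester synthesis), done with base and hot pyridine instead of mineral acid so that the benzyl ethers survive.

Step 7
Reactants: 11 3-ArD-pentanedioic acid
Product: 12 4-ArD-oxane-2,6-dione (3-ArD-glutaric anhydride)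
Conditions: Ac2O, 80 °C; evaporate
Reagents that add atoms: none
Why: Cyclodehydration of a glutaric acid to its six-membered cyclic anhydride with acetic anhydride.

Step 8
Reactants: 12 3-ArD-glutaric anhydride
Product: 13 (3S)-3-ArD-5-methoxy-5-oxopentanoic acid
Conditions: MeOH (10 equiv), (DHQD)2AQN (0.2 equiv), Et2O–PhMe, −20 °C
Reagents that add atoms: methanol, CO
Why: Desymmetrising alcoholysis of a prochiral cyclic anhydride under general-base catalysis by the quinuclidine nitrogen of the cinchona ether, which delivers methanol to one of the two carbonyl groups and so sets C4 under catalyst control, the chroman stereocentres being too remote to override it.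

Step 9
Reactants: 13 hemiester; 14 1-(benzyloxy)-4-bromobenzene
Product: 17 methyl (3S)-3-ArD-5-ArB-5-oxopentanoate, via acid chloride 15 (not isolated), via Grignard reagent 16 (not isolated)
Conditions: 13, 1-chloro-N,N,2-trimethylprop-1-en-1-amine, CH2Cl2, 0 °C; 14, Mg, THF; then combine, Fe(acac)3 (3 mol %), THF, −78 °C
Reagents that add atoms: none
Why: Iron-catalysed acylation of an aryl Grignard reagent with an acid chloride (formed under neutral conditions and used at once), which at −78 °C is far faster than attack on the methyl ester or on the product ketone, so that only the acid arm becomes the C2 aryl ketone.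

Step 10
Reactants: 17 keto ester
Product: 19 (1S,3R)-3-ArD-1-ArB-pentane-1,5-diol, via hydroxy ester 18 (not isolated)
Conditions: (R)-2-methyl-CBS-oxazaborolidine (0.2 equiv), BH3·SMe2, THF, −20 °C; then LiBH4, 0 °C → rt; aq. work-up
Reagents that add atoms: none
Why: CBS reduction, in which the (R)-oxazaborolidine–borane complex delivers hydride to the face of the aryl ketone (aryl as the large group) that gives the (S)-carbinol and so sets C2 by reagent control, followed by LiBH4 reduction of the ester, because an acyl group left here would lactonise onto the C2 alkoxide and be attacked by n-BuLi in step 12.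

Step 11
Reactants: 19 diol
Product: 20 (1S,3R)-3-ArD-1-ArB-5-[(tert-butyldimethylsilyl)oxy]pentan-1-ol
Conditions: TBSCl (1.05 equiv), imidazole, CH2Cl2, −20 °C → 0 °C
Reagents that add atoms: tert-butyldimethylsilyl chloride, CC(C)(C)[Si](C)(C)Cl
Why: Selective silylation of the primary hydroxyl over the hindered secondary benzylic one leaves only the C2 hydroxyl free.

Step 12
Reactants: 20 silyl ether alcohol; 21 trichloroethylene
Product: 25 tert-butyl{[(3R,5S)-3-ArD-5-ArB-5-(ethynyloxy)pentyl]oxy}dimethylsilane, via dichlorovinyl ether 22 (not isolated), via chloroethynyl ether 23 (not isolated), via lithium acetylide 24 (not isolated)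
Conditions: KH (2.2 equiv), 21 (1.1 equiv), THF, 0 °C → rt; then n-BuLi (2.5 equiv), −78 °C → −40 °C; MeOH, −78 °C; Et3N-washed silica, below 25 °C
Reagents that add atoms: none
Why: Ethynyl ether synthesis by addition of the potassium alkoxide to dichloroacetylene formed in situ, then dehydrochlorination and chlorine–lithium exchange of the 1,2-dichlorovinyl ether with n-BuLi and cold protonation; the C2–O bond is never broken, so C2 keeps its configuration, and silyl and benzyl ethers are inert to both bases.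

Step 13
Reactants: 25 ethynyl ether
Product: 26 (3R,5S)-3-ArD-5-ArB-5-(ethynyloxy)pentan-1-ol
Conditions: Bu4NF, THF, 0 °C
Reagents that add atoms: none
Why: Fluoride-mediated desilylation under basic conditions, which the acid-labile ethynyl ether tolerates.

Step 14
Reactants: 26 primary alcohol
Product: 27 (3S,5S)-3-ArD-5-ArB-5-(ethynyloxy)pentanal
Conditions: Dess–Martin periodinane, NaHCO3, CH2Cl2, 0 °C
Reagents that add atoms: none
Why: Dess–Martin oxidation buffered with NaHCO3 stops at the aldehyde and keeps the medium free of acid that would add to the ethynyl ether; C4 is β to the carbonyl and cannot epimerise.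

Step 15
Reactants: 27 aldehyde
Product: 28 (5R,7S)-5-ArD-7-ArB-7-(ethynyloxy)hept-1-en-3-ol (both C3 epimers)
Conditions: CH2=CHMgBr (1.3 equiv), THF, −78 °C; H2O
Reagents that add atoms: vinylmagnesium bromide, C=C[Mg]Br
Why: Grignard addition to the aldehyde, which at −78 °C is much faster than deprotonation of the acetylenic C–H; the new carbinol centre is left uncontrolled because it is oxidised in step 16.

Step 16
Reactants: 28 allylic alcohol
Product: 29 (5S,7S)-5-ArD-7-ArB-7-(ethynyloxy)hept-1-en-3-one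
Conditions: Dess–Martin periodinane, NaHCO3, CH2Cl2, 0 °C
Reagents that add atoms: none
Why: Dess–Martin oxidation of the allylic alcohol to the vinyl ketone under buffered, non-nucleophilic conditions that avoid conjugate addition.

Step 17
Reactants: 29 vinyl ketone
Product: 32 (5R,7S)-4-diazo-5-ArD-7-ArB-7-(ethynyloxy)hept-1-en-3-one, via lithium enolate 30 (not isolated), via trifluoroacetyl ketone 31 (not isolated)
Conditions: LiN(SiMe3)2 (1.05 equiv), THF, −78 °C; CF3CO2CH2CF3 (1.2 equiv); aq. work-up at pH 5–6; then MsN3 (1.05 equiv), Et3N, H2O (1 equiv), MeCN, 0 °C; used at once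
Reagents that add atoms: methanesulfonyl azide, CS(=O)(=O)N=[N+]=[N-]
Why: Detrifluoroacetylative (Regitz-type) diazo transfer: the only enolate the vinyl ketone can form (toward C4a) is C-trifluoroacetylated and the 1,3-diketone takes the diazo group from the sulfonyl azide with loss of the activating acyl group, the ketone being deprotonated in preference to the far less acidic acetylenic C–H and C4 not being enolisable.

Step 18
Reactants: 32 diazo enone ethynyl ether
Product: 37 (2R,3R)-3,5,7-tris(benzyloxy)-2-[4-(benzyloxy)phenyl]-8-{(2S,4S)-2-[4-(benzyloxy)phenyl]-7-hydroxychroman-4-yl}chromane, via vinylketene 33 (not isolated), via cyclobutenone 34 (not isolated), via dienylketene 35 (not isolated), via cyclohexadienone 36 (not isolated)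
Conditions: hν (365 nm LED), degassed PhMe (0.005 M), 20 °C; then 80 °C, 1 h
Reagents that add atoms: none
Why: Proposed new method: under irradiation the diazo ketone loses N2 with 1,2-shift of the vinyl group to the former diazo carbon (photo-Wolff rearrangement, forming C4a–C5), and the resulting vinylketene adds across its C7=C4a bond to the tethered ethynyl ether in a [2+2] cycloaddition (C7–C8 and C4a–C8a); electrocyclic 4π opening of the strained bicyclic 4-vinylcyclobutenone unveils a dienylketene, and 6π ring closure (C6–C7) followed by enolisation delivers the C7 phenol. The closest known chemistry is the intermolecular Danheiser benzannulation of photochemically generated vinylketenes with alkynyl ethers, together with intramolecular ketene–alkyne [2+2] cycloadditions; a tethered version that builds the oxygen heterocycle in the same operation is without precedent. Ring C closes in the [2+2] event as a six-membered ring through the O1–C2–C3–C4 tether (C4a–C8a bond), and ring A closes in the 6π electrocyclisation (C6–C7 bond) after the four-membered ring has opened. No stereocentre is created: C2 and C4 are spectators set in steps 10 and 8, and the quaternary centre that C4a becomes in the cyclobutenone is erased on ring opening. The selectivity required is regiochemical (O1 meta to the C7 hydroxyl) and is secured twice, geometrically by the tether, which lets only C8a reach C4a in a six-membered ring, and electronically because the nucleophilic terminal carbon C8 of the alkoxyalkyne bonds to the electrophilic ketene carbon C7; direct photolysis at room temperature favours the Wolff shift over 1,2-hydride migration from C4 and spares the heat-sensitive ethynyl ether until it is consumed, and high dilution suppresses ketene dimerisation.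

Step 19
Reactants: 37 penta-O-benzyl ether
Product: 38 (2R,3R)-8-[(2S,4S)-7-hydroxy-2-(4-hydroxyphenyl)chroman-4-yl]-2-(4-hydroxyphenyl)chromane-3,5,7-triol (target)
Conditions: H2 (1 atm), Pd(OH)2/C, THF–MeOH, rt
Reagents that add atoms: none
Why: Catalytic hydrogenolysis of the four aryl benzyl ethers and the secondary benzyl ether over Pd(OH)2; the ring C–O and C–C bonds at C2 and C4 of both flavan units are not cleaved under these mild conditions, as in the deprotection of benzylated proanthocyanidins.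

**Compound list**

1 | (−)-epiafzelechin, (2R,3R)-2-(4-hydroxyphenyl)chromane-3,5,7-triol | Oc1cc(O)c2C[C@@H](O)[C@@H](c3ccc(O)cc3)Oc2c1 | starting material
2 | (2R,3R)-5,7-bis(benzyloxy)-2-[4-(benzyloxy)phenyl]chroman-3-ol | c1c(OCc2ccccc2)cc(OCc2ccccc2)c2c1O[C@H](c1ccc(OCc3ccccc3)cc1)[C@H](O)C2 | intermediate
3 | (2R,3R)-3,5,7-tris(benzyloxy)-2-[4-(benzyloxy)phenyl]chromane (ArD–H) | c1c(OCc2ccccc2)cc(OCc2ccccc2)c2c1O[C@H](c1ccc(OCc3ccccc3)cc1)[C@H](OCc1ccccc1)C2 | intermediate
4 | (2R,3R)-8-bromo-3,5,7-tris(benzyloxy)-2-[4-(benzyloxy)phenyl]chromane (ArD–Br) | Brc1c(OCc2ccccc2)cc(OCc2ccccc2)c2c1O[C@H](c1ccc(OCc3ccccc3)cc1)[C@H](OCc1ccccc1)C2 | intermediate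
5 | ArD–Li, the 8-lithio derivative of 3 | [Li]c1c(OCc2ccccc2)cc(OCc2ccccc2)c2c1O[C@H](c1ccc(OCc3ccccc3)cc1)[C@H](OCc1ccccc1)C2 | intermediate
6 | ArD–CHO, (2R,3R)-3,5,7-tris(benzyloxy)-2-[4-(benzyloxy)phenyl]chromane-8-carbaldehyde | O=Cc1c(OCc2ccccc2)cc(OCc2ccccc2)c2c1O[C@H](c1ccc(OCc3ccccc3)cc1)[C@H](OCc1ccccc1)C2 | intermediate
7 | dimethyl malonate | COC(=O)CC(=O)OC | starting material
8 | dimethyl 2-(ArD-methylidene)malonate | COC(=O)C(C(=O)OC)=Cc1c(OCc2ccccc2)cc(OCc2ccccc2)c2c1O[C@H](c1ccc(OCc3ccccc3)cc1)[C@H](OCc1ccccc1)C2 | intermediate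
9 | tetramethyl 2-ArD-propane-1,1,3,3-tetracarboxylate | COC(=O)C(C(=O)OC)C(C(C(=O)OC)C(=O)OC)c1c(OCc2ccccc2)cc(OCc2ccccc2)c2c1O[C@H](c1ccc(OCc3ccccc3)cc1)[C@H](OCc1ccccc1)C2 | intermediate
10 | 2-ArD-propane-1,1,3,3-tetracarboxylic acid | OC(=O)C(C(O)=O)C(C(C(O)=O)C(O)=O)c1c(OCc2ccccc2)cc(OCc2ccccc2)c2c1O[C@H](c1ccc(OCc3ccccc3)cc1)[C@H](OCc1ccccc1)C2 | intermediate
11 | 3-ArD-pentanedioic acid | OC(=O)CC(CC(O)=O)c1c(OCc2ccccc2)cc(OCc2ccccc2)c2c1O[C@H](c1ccc(OCc3ccccc3)cc1)[C@H](OCc1ccccc1)C2 | intermediate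
12 | 4-ArD-oxane-2,6-dione (3-ArD-glutaric anhydride) | O=C1CC(CC(=O)O1)c1c(OCc2ccccc2)cc(OCc2ccccc2)c2c1O[C@H](c1ccc(OCc3ccccc3)cc1)[C@H](OCc1ccccc1)C2 | intermediate
13 | (3S)-3-ArD-5-methoxy-5-oxopentanoic acid | OC(=O)C[C@@H](CC(=O)OC)c1c(OCc2ccccc2)cc(OCc2ccccc2)c2c1O[C@H](c1ccc(OCc3ccccc3)cc1)[C@H](OCc1ccccc1)C2 | intermediate
14 | 1-(benzyloxy)-4-bromobenzene | Brc1ccc(OCc2ccccc2)cc1 | starting material
15 | methyl (3R)-3-ArD-5-chloro-5-oxopentanoate | ClC(=O)C[C@@H](CC(=O)OC)c1c(OCc2ccccc2)cc(OCc2ccccc2)c2c1O[C@H](c1ccc(OCc3ccccc3)cc1)[C@H](OCc1ccccc1)C2 | intermediate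
16 | [4-(benzyloxy)phenyl]magnesium bromide | Br[Mg]c1ccc(OCc2ccccc2)cc1 | intermediate
17 | methyl (3S)-3-ArD-5-ArB-5-oxopentanoate | O(Cc1ccccc1)c1ccc(cc1)C(=O)C[C@@H](CC(=O)OC)c1c(OCc2ccccc2)cc(OCc2ccccc2)c2c1O[C@H](c1ccc(OCc3ccccc3)cc1)[C@H](OCc1ccccc1)C2 | intermediate
18 | methyl (3S,5S)-3-ArD-5-ArB-5-hydroxypentanoate | O(Cc1ccccc1)c1ccc(cc1)[C@@H](O)C[C@@H](CC(=O)OC)c1c(OCc2ccccc2)cc(OCc2ccccc2)c2c1O[C@H](c1ccc(OCc3ccccc3)cc1)[C@H](OCc1ccccc1)C2 | intermediate
19 | (1S,3R)-3-ArD-1-ArB-pentane-1,5-diol | O(Cc1ccccc1)c1ccc(cc1)[C@@H](O)C[C@@H](CCO)c1c(OCc2ccccc2)cc(OCc2ccccc2)c2c1O[C@H](c1ccc(OCc3ccccc3)cc1)[C@H](OCc1ccccc1)C2 | intermediate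
20 | (1S,3R)-3-ArD-1-ArB-5-[(tert-butyldimethylsilyl)oxy]pentan-1-ol | O(Cc1ccccc1)c1ccc(cc1)[C@@H](O)C[C@@H](CCO[Si](C)(C)C(C)(C)C)c1c(OCc2ccccc2)cc(OCc2ccccc2)c2c1O[C@H](c1ccc(OCc3ccccc3)cc1)[C@H](OCc1ccccc1)C2 | intermediate
21 | trichloroethylene | ClC=C(Cl)Cl | starting material
22 | (E)-1,2-dichlorovinyl ether of 20 (3R,5S in the pentyl chain) | O(Cc1ccccc1)c1ccc(cc1)[C@@H](O/C(Cl)=C\Cl)C[C@@H](CCO[Si](C)(C)C(C)(C)C)c1c(OCc2ccccc2)cc(OCc2ccccc2)c2c1O[C@H](c1ccc(OCc3ccccc3)cc1)[C@H](OCc1ccccc1)C2 | intermediate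
23 | chloroethynyl ether of 20 (C2 and C4 as in 22) | O(Cc1ccccc1)c1ccc(cc1)[C@@H](OC#CCl)C[C@@H](CCO[Si](C)(C)C(C)(C)C)c1c(OCc2ccccc2)cc(OCc2ccccc2)c2c1O[C@H](c1ccc(OCc3ccccc3)cc1)[C@H](OCc1ccccc1)C2 | intermediate
24 | lithium acetylide of 25 | O(Cc1ccccc1)c1ccc(cc1)[C@@H](OC#C[Li])C[C@@H](CCO[Si](C)(C)C(C)(C)C)c1c(OCc2ccccc2)cc(OCc2ccccc2)c2c1O[C@H](c1ccc(OCc3ccccc3)cc1)[C@H](OCc1ccccc1)C2 | intermediate
25 | tert-butyl{[(3R,5S)-3-ArD-5-ArB-5-(ethynyloxy)pentyl]oxy}dimethylsilane | O(Cc1ccccc1)c1ccc(cc1)[C@@H](OC#C)C[C@@H](CCO[Si](C)(C)C(C)(C)C)c1c(OCc2ccccc2)cc(OCc2ccccc2)c2c1O[C@H](c1ccc(OCc3ccccc3)cc1)[C@H](OCc1ccccc1)C2 | intermediate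
26 | (3R,5S)-3-ArD-5-ArB-5-(ethynyloxy)pentan-1-ol | O(Cc1ccccc1)c1ccc(cc1)[C@@H](OC#C)C[C@@H](CCO)c1c(OCc2ccccc2)cc(OCc2ccccc2)c2c1O[C@H](c1ccc(OCc3ccccc3)cc1)[C@H](OCc1ccccc1)C2 | intermediate
27 | (3S,5S)-3-ArD-5-ArB-5-(ethynyloxy)pentanal | O(Cc1ccccc1)c1ccc(cc1)[C@@H](OC#C)C[C@@H](CC=O)c1c(OCc2ccccc2)cc(OCc2ccccc2)c2c1O[C@H](c1ccc(OCc3ccccc3)cc1)[C@H](OCc1ccccc1)C2 | intermediate
28 | (5R,7S)-5-ArD-7-ArB-7-(ethynyloxy)hept-1-en-3-ol, both C3 epimers | O(Cc1ccccc1)c1ccc(cc1)[C@@H](OC#C)C[C@@H](CC(O)C=C)c1c(OCc2ccccc2)cc(OCc2ccccc2)c2c1O[C@H](c1ccc(OCc3ccccc3)cc1)[C@H](OCc1ccccc1)C2 | intermediate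
29 | (5S,7S)-5-ArD-7-ArB-7-(ethynyloxy)hept-1-en-3-one | O(Cc1ccccc1)c1ccc(cc1)[C@@H](OC#C)C[C@@H](CC(=O)C=C)c1c(OCc2ccccc2)cc(OCc2ccccc2)c2c1O[C@H](c1ccc(OCc3ccccc3)cc1)[C@H](OCc1ccccc1)C2 | intermediate
30 | lithium enolate of 29 toward C4a (C2 and C4 as in 29) | O(Cc1ccccc1)c1ccc(cc1)[C@@H](OC#C)C[C@@H](C=C(O[Li])C=C)c1c(OCc2ccccc2)cc(OCc2ccccc2)c2c1O[C@H](c1ccc(OCc3ccccc3)cc1)[C@H](OCc1ccccc1)C2 | intermediate
31 | 4-(trifluoroacetyl) derivative of 29 (C4a epimers and enol forms; C2 and C4 as in 29) | O(Cc1ccccc1)c1ccc(cc1)[C@@H](OC#C)C[C@@H](C(C(=O)C(F)(F)F)C(=O)C=C)c1c(OCc2ccccc2)cc(OCc2ccccc2)c2c1O[C@H](c1ccc(OCc3ccccc3)cc1)[C@H](OCc1ccccc1)C2 | intermediate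
32 | (5R,7S)-4-diazo-5-ArD-7-ArB-7-(ethynyloxy)hept-1-en-3-one (key-step precursor) | O(Cc1ccccc1)c1ccc([C@@H](OC#C)C[C@H](c2c(OCc3ccccc3)cc(OCc3ccccc3)c3c2O[C@H](c2ccc(OCc4ccccc4)cc2)[C@H](OCc2ccccc2)C3)C(=[N+]=[N-])C(=O)C=C)cc1 | intermediate
33 | vinylketene O=C7=C4a(C4)–C5=C6 (C2 and C4 as in 32) | O(Cc1ccccc1)c1ccc([C@@H](OC#C)C[C@H](c2c(OCc3ccccc3)cc(OCc3ccccc3)c3c2O[C@H](c2ccc(OCc4ccccc4)cc2)[C@H](OCc2ccccc2)C3)C(=C=O)C=C)cc1 | intermediate
34 | 3-ArB-5-ArD-6-ethenyl-2-oxabicyclo[4.2.0]oct-1(8)-en-7-one (C2 and C4 as in 32; C4a epimers) | O(Cc1ccccc1)c1ccc(cc1)[C@@H]2C[C@H](c3c(OCc4ccccc4)cc(OCc4ccccc4)c4c3O[C@H](c3ccc(OCc5ccccc5)cc3)[C@H](OCc3ccccc3)C4)C3(C=C)C(=O)C=C3O2 | intermediate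
35 | dienylketene: 2-ArB-4-ArD-5-ethenyl-6-(2-oxoethenyl)-3,4-dihydro-2H-pyran (C2 and C4 as in 32) | O(Cc1ccccc1)c1ccc(cc1)[C@@H]2C[C@H](c3c(OCc4ccccc4)cc(OCc4ccccc4)c4c3O[C@H](c3ccc(OCc5ccccc5)cc3)[C@H](OCc3ccccc3)C4)C(C=C)=C(C=C=O)O2 | intermediate
36 | cyclohexadienone tautomer of 37: 2-ArB-4-ArD-3,4-dihydro-2H-chromen-7(6H)-one | O(Cc1ccccc1)c1ccc(cc1)[C@@H]2C[C@H](c3c(OCc4ccccc4)cc(OCc4ccccc4)c4c3O[C@H](c3ccc(OCc5ccccc5)cc3)[C@H](OCc3ccccc3)C4)C3=CCC(=O)C=C3O2 | intermediate
37 | (2R,3R)-3,5,7-tris(benzyloxy)-2-[4-(benzyloxy)phenyl]-8-{(2S,4S)-2-[4-(benzyloxy)phenyl]-7-hydroxychroman-4-yl}chromane | O(Cc1ccccc1)c1ccc([C@@H]2C[C@H](c3c(OCc4ccccc4)cc(OCc4ccccc4)c4c3O[C@H](c3ccc(OCc5ccccc5)cc3)[C@H](OCc3ccccc3)C4)c3ccc(O)cc3O2)cc1 | intermediate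
38 | (2R,3R)-8-[(2S,4S)-7-hydroxy-2-(4-hydroxyphenyl)chroman-4-yl]-2-(4-hydroxyphenyl)chromane-3,5,7-triol | Oc1ccc([C@@H]2C[C@H](c3c(O)cc(O)c4c3O[C@H](c3ccc(O)cc3)[C@H](O)C4)c3ccc(O)cc3O2)cc1 | target

**Count and risk**

Total step count: 19. Longest linear sequence: 19 steps from 1; compound 7 enters in steps 4 and 5, compound 14 in step 9 and compound 21 in step 12.

Steps most likely to fail:

1. Step 18 (key step).
   - What may go wrong: 1,2-hydride migration from C4 competing with the Wolff shift; dipolar cycloaddition of the diazo group onto the tethered alkyne before irradiation; ketene dimerisation; or a tethered [2+2] too slow to compete with these.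

2. Step 17.
   - What may go wrong: Michael oligomerisation of the enolate of the unsubstituted vinyl ketone before acyl transfer; metalation of the acetylenic C–H; or cycloaddition of the sulfonyl azide with the ethynyl ether if the azide is used in excess or warm.
   - Fallback (sets out from 27 and comes back at 37): the enone is made non-polymerisable by a removable silyl group on its terminus. (E)-2-(Trimethylsilyl)vinylmagnesium bromide is added to 27 at −78 °C to give the silylated allylic alcohol F1. Buffered Dess–Martin oxidation gives the β-silyl enone F2. The diazo transfer of step 17, which is routine for β-substituted enones, gives the silylated diazo enone F3. Irradiation as in step 18 gives the 6-trimethylsilyl phenol F4 (or its O-silyl isomer). Protodesilylation ortho to the phenol (Bu4NF, THF) gives 37.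

3. Step 12.
   - What may go wrong: loss of the benzylic ethynyl ether by retro-ene fragmentation, sigmatropic rearrangement or hydration during its isolation and the three operations that follow.
   - Fallback (sets out from 22 and comes back at 28): the reaction is stopped after the KH/trichloroethylene stage and the robust dichlorovinyl ether 22 is isolated and carried forward. Bu4NF gives the dichlorovinyl ether alcohol F5, Dess–Martin oxidation the aldehyde F6, and CH2=CHMgBr at −78 °C the allylic alcohol F7. n-BuLi (3.5 equiv, −78 °C) followed by MeOH then unveils the alkyne on the allylic alkoxide and gives 28 directly, so the ethynyl ether has to survive only one oxidation and the diazo transfer.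

**Further compounds**

F1 | step 17 | (1E,5R,7S)-5-ArD-7-ArB-7-(ethynyloxy)-1-(trimethylsilyl)hept-1-en-3-ol, both C3 epimers | O(Cc1ccccc1)c1ccc(cc1)[C@@H](OC#C)C[C@@H](CC(O)/C=C/[Si](C)(C)C)c1c(OCc2ccccc2)cc(OCc2ccccc2)c2c1O[C@H](c1ccc(OCc3ccccc3)cc1)[C@H](OCc1ccccc1)C2
F2 | step 17 | (1E,5S,7S)-5-ArD-7-ArB-7-(ethynyloxy)-1-(trimethylsilyl)hept-1-en-3-one | O(Cc1ccccc1)c1ccc(cc1)[C@@H](OC#C)C[C@@H](CC(=O)/C=C/[Si](C)(C)C)c1c(OCc2ccccc2)cc(OCc2ccccc2)c2c1O[C@H](c1ccc(OCc3ccccc3)cc1)[C@H](OCc1ccccc1)C2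
F3 | step 17 | (1E,5R,7S)-4-diazo-5-ArD-7-ArB-7-(ethynyloxy)-1-(trimethylsilyl)hept-1-en-3-one | O(Cc1ccccc1)c1ccc(cc1)[C@@H](OC#C)C[C@@H](C(=[N+]=[N-])C(=O)/C=C/[Si](C)(C)C)c1c(OCc2ccccc2)cc(OCc2ccccc2)c2c1O[C@H](c1ccc(OCc3ccccc3)cc1)[C@H](OCc1ccccc1)C2
F4 | step 17 | 6-(trimethylsilyl) derivative of 37 | O(Cc1ccccc1)c1ccc([C@@H]2C[C@H](c3c(OCc4ccccc4)cc(OCc4ccccc4)c4c3O[C@H](c3ccc(OCc5ccccc5)cc3)[C@H](OCc3ccccc3)C4)c3cc([Si](C)(C)C)c(O)cc3O2)cc1
F5 | step 12 | (3R,5S)-3-ArD-5-ArB-5-{[(E)-1,2-dichloroethenyl]oxy}pentan-1-ol | O(Cc1ccccc1)c1ccc(cc1)[C@@H](O/C(Cl)=C\Cl)C[C@@H](CCO)c1c(OCc2ccccc2)cc(OCc2ccccc2)c2c1O[C@H](c1ccc(OCc3ccccc3)cc1)[C@H](OCc1ccccc1)C2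
F6 | step 12 | (3S,5S)-3-ArD-5-ArB-5-{[(E)-1,2-dichloroethenyl]oxy}pentanal | O(Cc1ccccc1)c1ccc(cc1)[C@@H](O/C(Cl)=C\Cl)C[C@@H](CC=O)c1c(OCc2ccccc2)cc(OCc2ccccc2)c2c1O[C@H](c1ccc(OCc3ccccc3)cc1)[C@H](OCc1ccccc1)C2
F7 | step 12 | (5R,7S)-5-ArD-7-ArB-7-{[(E)-1,2-dichloroethenyl]oxy}hept-1-en-3-ol, both C3 epimers | O(Cc1ccccc1)c1ccc(cc1)[C@@H](O/C(Cl)=C\Cl)C[C@@H](CC(O)C=C)c1c(OCc2ccccc2)cc(OCc2ccccc2)c2c1O[C@H](c1ccc(OCc3ccccc3)cc1)[C@H](OCc1ccccc1)C2
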